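Ring C of dysidenone A is a cyclopentenone whose ester-bearing carbon C1′ sits between C2′ (a CH) and C5′ (carrying the C11 methylene): the pattern of a benzene ring that has lost one carbon. The plan therefore builds ring C as an arene and contracts it late. Irradiation of an ortho-quinone diazide in methanol (photo-Wolff) forms the C1′–C2′ bond, the five-membered ring and the methyl ester in one operation. Its precursor is a 6-diazocyclohexa-2,4-dienone bearing OMe, a triisopropylsilyloxy group and the complete trans-decalin, reached from an aminophenol by standard arene chemistry; ring C stereocentres are installed afterwards.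

Key step: step 19

Remarks before the steps
- Numbering: decalin C1–C8a and C11, ring C C1′–C5′ as in the target; arene carbons Ar-C1 (bears C11), Ar-C2 (silyloxy), Ar-C3 (OMe), Ar-C4, Ar-C5, Ar-C6.
- Abbreviations: DecCH2 = [(1R,2R,4aS,8aS)-1,2,4a,5-tetramethyl-1,2,3,4,4a,7,8,8a-octahydronaphthalen-2-yl]methyl; ArCH2 = 3-methoxy-2-[(triisopropylsilyl)oxy]benzyl; TIPS = triisopropylsilyl.
- Design of the precursor: one TIPS ether is carried from step 6 to the diazide, chosen to survive dissolving metal, base and dilute acid. The oxygen that ends as the ester carbonyl is put on Ar-C5 by C–H borylation, and the nitrogen on Ar-C6 by azo coupling, so no nitrating agent meets the hydroquinone monoether or the ring A alkene.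
- Assumption (chemistry): the chiral NHC ligand of step 1 and the camphor-derived oxaziridine of step 21 are available in both enantiomeric forms, and the enantiomer used in each step is the one that gives the drawn configuration.

Step 1
Reactants: 1 2-methylcyclohex-2-en-1-one; 2 isopropenylmagnesium bromide; 3 allyl iodide
Product: 5 (2S,3S)-2-methyl-2-(prop-2-en-1-yl)-3-(prop-1-en-2-yl)cyclohexan-1-one, via magnesium enolate 4 (not isolated)
Conditions: Cu(OTf)2 (4 mol%), chiral N-mesityl N′-(hydroxyalkyl)imidazolinium hexafluorophosphate (tert-leucinol-derived NHC precursor, 5 mol%), Et2O, −30 °C; then allyl iodide, DMPU, −30 → 25 °C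
Reagents that add atoms: isopropenylmagnesium bromide (2), CC(=C)[Mg]Br; allyl iodide (3), C=CCI
Why: Copper-catalysed asymmetric conjugate addition of the alkenyl Grignard reagent to the α-methyl enone, in which the chiral NHC ligand sets the future C8a centre (3S), is followed by allylation of the regiodefined magnesium enolate anti to the new isopropenyl group, which sets the quaternary future C4a centre (2S, trans).

Step 2
Reactants: 5 (2S,3S)-2-methyl-2-(prop-2-en-1-yl)-3-(prop-1-en-2-yl)cyclohexan-1-one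
Product: 6 (6S,7S)-6-methyl-6-(prop-2-en-1-yl)-7-(prop-1-en-2-yl)-1,4-dioxaspiro[4.5]decane
Conditions: (TMSOCH2)2, TMSOTf (5 mol%), CH2Cl2, −78 → −20 °C
Reagents that add atoms: 1,2-bis(trimethylsilyloxy)ethane, C[Si](C)(C)OCCO[Si](C)(C)C
Why: Noyori ketalisation (silyl-transfer acetalisation) protects the hindered ring A ketone at low temperature without acid strong enough to isomerise the two alkenes, and touches no stereocentre.

Step 3
Reactants: 6 (6S,7S)-6-methyl-6-(prop-2-en-1-yl)-7-(prop-1-en-2-yl)-1,4-dioxaspiro[4.5]decane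
Product: 8 2-[(6S,7R)-7-acetyl-6-methyl-1,4-dioxaspiro[4.5]decan-6-yl]acetaldehyde, via bis-ozonide 7 (not isolated)
Conditions: O3, CH2Cl2, −78 °C; then PPh3, −78 → 25 °C
Reagents that add atoms: ozone, [O-][O+]=O
Why: Ozonolysis with reductive work-up cleaves both terminal alkenes in one operation, giving the C1 acetyl group and the C3 aldehyde of ring B.

Step 4
Reactants: 8 2-[(6S,7R)-7-acetyl-6-methyl-1,4-dioxaspiro[4.5]decan-6-yl]acetaldehyde
Product: 10 (4aS,8aR)-5,5-ethylenedioxy-4a-methyl-4a,5,6,7,8,8a-hexahydronaphthalen-1(4H)-one (trans-fused), via aldol adduct 9 (not isolated)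
Conditions: KOH, MeOH, 0 → 50 °C
Reagents that add atoms: none
Why: Intramolecular aldol condensation (6-enolendo-exo-trig, then E1cB dehydration) joins C2 to C3 and closes ring B as the enone, the only ring size open to the keto aldehyde, and the trans ring fusion set in step 1 is also the thermodynamic one if C8a should enolise (compare 5α-6-oxo steroids).

Step 5
Reactants: 10 (4aS,8aR)-5,5-ethylenedioxy-4a-methyl-4a,5,6,7,8,8a-hexahydronaphthalen-1(4H)-one
Product: 11 (4aS,8aR)-5,5-ethylenedioxy-2-iodo-4a-methyl-4a,5,6,7,8,8a-hexahydronaphthalen-1(4H)-one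
Conditions: I2, pyridine, CH2Cl2, 0 → 25 °C
Reagents that add atoms: iodine, II
Why: Johnson α-iodination (conjugate addition of pyridine, iodination of the enolate, elimination) puts iodine on C2 of the enone.

Step 6
Reactants: 12 o-vanillin (2-hydroxy-3-methoxybenzaldehyde)
Product: 13 3-methoxy-2-[(triisopropylsilyl)oxy]benzaldehyde
Conditions: TIPSCl, imidazole, DMF, 25 °C
Reagents that add atoms: chlorotri(propan-2-yl)silane, CC(C)[Si](Cl)(C(C)C)C(C)C
Why: Silyl ether formation on the phenol; the bulky TIPS group is chosen because the same ether has to survive dissolving metal, base and dilute acid before it ends as the enol ether of the photoproduct.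

Step 7
Reactants: 13 3-methoxy-2-[(triisopropylsilyl)oxy]benzaldehyde
Product: 14 {3-methoxy-2-[(triisopropylsilyl)oxy]phenyl}methanol
Conditions: NaBH4, THF/MeOH, −20 → 0 °C
Reagents that add atoms: none
Why: Borohydride reduction of the aldehyde, run cold so that the bulky silyl group does not migrate from the phenolic to the benzylic oxygen.

Step 8
Reactants: 14 {3-methoxy-2-[(triisopropylsilyl)oxy]phenyl}methanol
Product: 15 [2-(chloromethyl)-6-methoxyphenoxy]triisopropylsilane
Conditions: SOCl2, pyridine, CH2Cl2, 0 °C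
Reagents that add atoms: thionyl chloride, O=S(Cl)Cl
Why: Deoxychlorination through the chlorosulfite gives the benzylic chloride, the substrate type that inserts zinc cleanly.

Step 9
Reactants: 15 [2-(chloromethyl)-6-methoxyphenoxy]triisopropylsilane; 11 (4aS,8aR)-5,5-ethylenedioxy-2-iodo-4a-methyl-4a,5,6,7,8,8a-hexahydronaphthalen-1(4H)-one
Product: 17 (4aS,8aR)-5,5-ethylenedioxy-4a-methyl-2-(ArCH2)-4a,5,6,7,8,8a-hexahydronaphthalen-1(4H)-one, via benzylzinc chloride 16 (not isolated)
Conditions: Zn dust, LiCl, THF, 25 °C; then 11, Pd(OAc)2 (2 mol%), SPhos (4 mol%), THF, 25 °C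
Reagents that add atoms: none
Why: LiCl-assisted zinc insertion (Knochel) makes the benzylic zinc reagent, and Negishi cross-coupling with the α-iodoenone forms the C2–C11 bond under neutral conditions that leave C8a untouched.

Step 10
Reactants: 17 (4aS,8aR)-5,5-ethylenedioxy-4a-methyl-2-(ArCH2)-4a,5,6,7,8,8a-hexahydronaphthalen-1(4H)-one
Product: 19 (2R,4aS,8aR)-5,5-ethylenedioxy-2,4a-dimethyl-2-(ArCH2)octahydronaphthalen-1(2H)-one, via lithium enolate 18 (not isolated)
Conditions: Li, NH3(l)/THF, t-BuOH (1 equiv), −78 °C; isoprene; then MeI, −78 → −33 °C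
Reagents that add atoms: iodomethane, CI
Why: Stork reductive alkylation: dissolving-metal reduction gives the C1–C2 enolate regiospecifically and methyl iodide attacks C2 axially from the α face, anti to the C4a angular methyl, so the quaternary centre carries α-methyl and β-arylmethyl (2R).

Step 11
Reactants: 19 (2R,4aS,8aR)-5,5-ethylenedioxy-2,4a-dimethyl-2-(ArCH2)octahydronaphthalen-1(2H)-one
Product: 20 (2R,4aS,8aS)-5,5-ethylenedioxy-2,4a-dimethyl-1-methylidene-2-(ArCH2)decahydronaphthalene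
Conditions: Cp2TiMe2, toluene, 70 °C, dark
Reagents that add atoms: dimethyltitanocene (Cp2TiMe2), C[Ti+2]C.[cH-]1cccc1.[cH-]1cccc1
Why: Petasis methylenation, a non-basic titanium-carbene olefination suited to a hindered ketone whose neighbouring C8a–H must not epimerise.

Step 12
Reactants: 20 (2R,4aS,8aS)-5,5-ethylenedioxy-2,4a-dimethyl-1-methylidene-2-(ArCH2)decahydronaphthalene
Product: 21 (1R,2R,4aS,8aS)-5,5-ethylenedioxy-1,2,4a-trimethyl-2-(ArCH2)decahydronaphthalene
Conditions: H2 (3 bar), PtO2, EtOAc, 25 °C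
Reagents that add atoms: none
Why: Catalytic hydrogenation adds hydrogen syn from the α face, because the β face above C1 is shielded by the syn-axial C4a methyl and the C2 arylmethyl group, which places the new C1 methyl β (axial, 1R).

Step 13
Reactants: 21 (1R,2R,4aS,8aS)-5,5-ethylenedioxy-1,2,4a-trimethyl-2-(ArCH2)decahydronaphthalene
Product: 22 (1R,2R,4aS,8aS)-1,2,4a-trimethyl-2-(ArCH2)octahydronaphthalen-5(1H)-one (target numbering, ketone at C5)
Conditions: 2 M HCl, THF, 45 °C
Reagents that add atoms: water, O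
Why: Acid-catalysed ketal hydrolysis frees the ring A ketone, with the hindered aryl silyl ether stable to dilute acid.

Step 14
Reactants: 22 (1R,2R,4aS,8aS)-1,2,4a-trimethyl-2-(ArCH2)octahydronaphthalen-5(1H)-one
Product: 24 (1R,2R,4aS,8aS)-1,2,4a-trimethyl-2-(ArCH2)-1,2,3,4,4a,7,8,8a-octahydronaphthalen-5-yl trifluoromethanesulfonate, via potassium enolate 23 (not isolated)
Conditions: KN(SiMe3)2, THF, −78 °C; then PhNTf2, −78 → 0 °C
Reagents that add atoms: N-phenylbis(trifluoromethanesulfonimide), O=S(=O)(N(c1ccccc1)S(=O)(=O)C(F)(F)F)C(F)(F)F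
Why: Enolisation is possible only toward C6 because C4a is quaternary, and O-sulfonylation of the potassium enolate with PhNTf2 gives the alkenyl triflate.

Step 15
Reactants: 24 (1R,2R,4aS,8aS)-1,2,4a-trimethyl-2-(ArCH2)-1,2,3,4,4a,7,8,8a-octahydronaphthalen-5-yl trifluoromethanesulfonate
Product: 25 triisopropyl[2-methoxy-6-(DecCH2)phenoxy]silane
Conditions: MeMgBr, Fe(acac)3 (5 mol%), THF/NMP, −30 → 0 °C
Reagents that add atoms: methylmagnesium bromide, C[Mg]Br
Why: Iron-catalysed cross-coupling of the alkenyl triflate with the methyl Grignard reagent (Fürstner–Kumada type) installs the C5 methyl and fixes the C5=C6 alkene without regioisomers.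

Step 16
Reactants: 25 triisopropyl[2-methoxy-6-(DecCH2)phenoxy]silane
Product: 27 3-methoxy-5-(DecCH2)-4-[(triisopropylsilyl)oxy]phenol, via aryl boronate 26 (not isolated)
Conditions: [Ir(OMe)(cod)]2 (1.5 mol%), dtbpy (3 mol%), B2pin2, THF, 65 °C; then 30% H2O2, 2 M NaOH, 0 °C
Reagents that add atoms: hydrogen peroxide, OO
Why: Iridium-catalysed C–H borylation (Hartwig–Miyaura) is sterically controlled and goes to Ar-C5, the only arene C–H with no ortho substituent, and alkaline peroxide then oxidises the C–B bond to the phenol at the same position.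

Step 17
Reactants: 27 3-methoxy-5-(DecCH2)-4-[(triisopropylsilyl)oxy]phenol
Product: 29 2-amino-5-methoxy-3-(DecCH2)-4-[(triisopropylsilyl)oxy]phenol, via azo dye 28 (not isolated)
Conditions: 4-diazoniobenzenesulfonate, Na2CO3, THF/H2O, 0 °C; then Na2S2O4, 45 °C, argon
Reagents that add atoms: 4-diazoniobenzenesulfonate, [O-]S(=O)(=O)c1ccc(cc1)[N+]#N
Why: Azo coupling (electrophilic aromatic substitution by the diazonium ion on the phenoxide, para position blocked) should go ortho to the hydroxyl at Ar-C6, para to the methoxy group, and dithionite then cleaves the N=N bond to the ortho-aminophenol without any nitrating agent near the alkene.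

Step 18
Reactants: 29 2-amino-5-methoxy-3-(DecCH2)-4-[(triisopropylsilyl)oxy]phenol
Product: 30 6-diazo-3-methoxy-5-(DecCH2)-4-[(triisopropylsilyl)oxy]cyclohexa-2,4-dien-1-one
Conditions: isoamyl nitrite, AcOH (cat.), THF, 0 °C, dark
Reagents that add atoms: isoamyl nitrite (3-methylbutyl nitrite), CC(C)CCON=O
Why: Diazotisation of the amine with an alkyl nitrite and loss of the phenolic proton give the neutral ortho-quinone diazide (diazo oxide), with N2 on Ar-C6 next to the benzylic carbon.

Step 19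
Reactants: 30 6-diazo-3-methoxy-5-(DecCH2)-4-[(triisopropylsilyl)oxy]cyclohexa-2,4-dien-1-one; 31 methanol
Product: 33 methyl 3-methoxy-5-(DecCH2)-4-[(triisopropylsilyl)oxy]cyclopenta-2,4-diene-1-carboxylate (C1′ labile, one epimer drawn), via ketene 32 (not isolated)
Conditions: hν (365 nm), MeOH/CH2Cl2, −40 °C, argon
Reagents that add atoms: methanol (31), CO
Why: Excitation expels N2 from the diazide and, because the diazo and carbonyl groups are held s-cis in the ring, ring carbon C2′ shifts in the same event from the carbonyl carbon to the diazo carbon C1′, which leaves a cyclopentadienylidene ketene whose former carbonyl carbon is now exocyclic. Methanol adds to the ketene and the resulting enol tautomerises to the methyl ester. The closest known reaction is the Süs photolysis of ortho-quinone diazides, the photochemical Wolff rearrangement used with diazonaphthoquinones. The five-membered ring is not closed by a cyclisation but by ring contraction through the 1,2-shift (six to five atoms, new C1′–C2′ bond). No lasting stereocentre is created, since C1′–H is acidic and epimerises. The step needs rearrangement to beat carbene O–H insertion and an unambiguous substituent pattern: the fixed s-cis geometry favours the concerted shift, migration is open only to the ring carbon on the carbonyl group so OMe, OSi and C11 must end on C3′, C4′ and C5′, and the low temperature suppresses 1,5-hydrogen shifts of the cyclopentadiene.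

Step 20
Reactants: 33 methyl 3-methoxy-5-(DecCH2)-4-[(triisopropylsilyl)oxy]cyclopenta-2,4-diene-1-carboxylate
Product: 34 methyl 3-methoxy-4-oxo-5-(DecCH2)cyclopent-2-ene-1-carboxylate (mixture of C1′ and C5′ epimers)
Conditions: Bu4NF, AcOH, THF, −78 °C
Reagents that add atoms: none
Why: Fluoride-induced cleavage of the silyl dienol ether at −78 °C with acetic acid as proton source gives the C4′ ketone by C5′ protonation before the cyclopentadiene can isomerise; C1′ and C5′ stay epimeric at this stage.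

Step 21
Reactants: 34 methyl 3-methoxy-4-oxo-5-(DecCH2)cyclopent-2-ene-1-carboxylate
Product: 37 dysidenone A, via sodium dienolate 35 (not isolated), via C5′ epimer 36 (not isolated)
Conditions: NaN(SiMe3)2, THF, −78 °C; (camphorylsulfonyl)oxaziridine (enantiomer that gives the required C1′ configuration), −78 → −40 °C; AcOH; then DBU (0.2 equiv), CH2Cl2, 0 °C
Reagents that add atoms: (camphorylsulfonyl)oxaziridine (configuration not encoded in the SMILES), CC1(C)C2CCC13CS(=O)(=O)N4OC34C2
Why: Davis enolate hydroxylation: deprotonation at the doubly activated C1′ and oxygen transfer from the camphor-derived oxaziridine set C1′ under reagent control (1′S), and base then equilibrates the enolisable C5′ so that the C11 methylene lies trans to the hydroxyl (5′R).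

Compound list
1 | 2-methylcyclohex-2-en-1-one | CC1=CCCCC1=O | starting material
2 | isopropenylmagnesium bromide | CC(=C)[Mg]Br | starting material
3 | allyl iodide (3-iodoprop-1-ene) | C=CCI | starting material
4 | bromomagnesium (3S)-2-methyl-3-(prop-1-en-2-yl)cyclohex-1-en-1-olate | CC1=C(O[Mg]Br)CCC[C@H]1C(C)=C | intermediate
5 | (2S,3S)-2-methyl-2-(prop-2-en-1-yl)-3-(prop-1-en-2-yl)cyclohexan-1-one | C=CC[C@]1(C)C(=O)CCC[C@H]1C(C)=C | intermediate
6 | (6S,7S)-6-methyl-6-(prop-2-en-1-yl)-7-(prop-1-en-2-yl)-1,4-dioxaspiro[4.5]decane | C=CC[C@]1(C)C2(OCCO2)CCC[C@H]1C(C)=C | intermediate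
7 | bis-ozonide of 6 (both alkenes as 1,2,4-trioxolanes) | C1(OCOO1)C[C@]2(C)C3(OCCO3)CCC[C@H]2C4(C)OCOO4 | intermediate
8 | 2-[(6S,7R)-7-acetyl-6-methyl-1,4-dioxaspiro[4.5]decan-6-yl]acetaldehyde | O=CC[C@]1(C)C2(OCCO2)CCC[C@H]1C(C)=O | intermediate
9 | (4aS,8aR)-5,5-ethylenedioxy-3-hydroxy-4a-methyloctahydronaphthalen-1(2H)-one (aldol adduct, C3 unassigned) | C1C(O)C[C@]2(C)C3(OCCO3)CCC[C@H]2C1=O | intermediate
10 | (4aS,8aR)-5,5-ethylenedioxy-4a-methyl-4a,5,6,7,8,8a-hexahydronaphthalen-1(4H)-one | C1=CC[C@]2(C)C3(OCCO3)CCC[C@H]2C1=O | intermediate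
11 | (4aS,8aR)-5,5-ethylenedioxy-2-iodo-4a-methyl-4a,5,6,7,8,8a-hexahydronaphthalen-1(4H)-one | IC1=CC[C@]2(C)C3(OCCO3)CCC[C@H]2C1=O | intermediate
12 | o-vanillin (2-hydroxy-3-methoxybenzaldehyde) | COc1cccc(C=O)c1O | starting material
13 | 3-methoxy-2-[(triisopropylsilyl)oxy]benzaldehyde | COc1cccc(C=O)c1O[Si](C(C)C)(C(C)C)C(C)C | intermediate
14 | {3-methoxy-2-[(triisopropylsilyl)oxy]phenyl}methanol | COc1cccc(CO)c1O[Si](C(C)C)(C(C)C)C(C)C | intermediate
15 | [2-(chloromethyl)-6-methoxyphenoxy]triisopropylsilane | COc1cccc(CCl)c1O[Si](C(C)C)(C(C)C)C(C)C | intermediate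
16 | {3-methoxy-2-[(triisopropylsilyl)oxy]benzyl}zinc chloride | COc1cccc(C[Zn]Cl)c1O[Si](C(C)C)(C(C)C)C(C)C | intermediate
17 | (4aS,8aR)-5,5-ethylenedioxy-4a-methyl-2-(ArCH2)-4a,5,6,7,8,8a-hexahydronaphthalen-1(4H)-one | COc1cccc(CC2=CC[C@]3(C)C4(OCCO4)CCC[C@H]3C2=O)c1O[Si](C(C)C)(C(C)C)C(C)C | intermediate
18 | lithium (4aS,8aR)-5,5-ethylenedioxy-4a-methyl-2-(ArCH2)-3,4,4a,5,6,7,8,8a-octahydronaphthalen-1-olate | COc1cccc(CC=2CC[C@]3(C)C4(OCCO4)CCC[C@H]3C=2O[Li])c1O[Si](C(C)C)(C(C)C)C(C)C | intermediate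
19 | (2R,4aS,8aR)-5,5-ethylenedioxy-2,4a-dimethyl-2-(ArCH2)octahydronaphthalen-1(2H)-one | COc1cccc(C[C@@]2(C)CC[C@]3(C)C4(OCCO4)CCC[C@H]3C2=O)c1O[Si](C(C)C)(C(C)C)C(C)C | intermediate
20 | (2R,4aS,8aS)-5,5-ethylenedioxy-2,4a-dimethyl-1-methylidene-2-(ArCH2)decahydronaphthalene | COc1cccc(C[C@@]2(C)CC[C@]3(C)C4(OCCO4)CCC[C@H]3C2=C)c1O[Si](C(C)C)(C(C)C)C(C)C | intermediate
21 | (1R,2R,4aS,8aS)-5,5-ethylenedioxy-1,2,4a-trimethyl-2-(ArCH2)decahydronaphthalene | COc1cccc(C[C@@]2(C)CC[C@]3(C)C4(OCCO4)CCC[C@H]3[C@H]2C)c1O[Si](C(C)C)(C(C)C)C(C)C | intermediate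
22 | (1R,2R,4aS,8aS)-1,2,4a-trimethyl-2-(ArCH2)octahydronaphthalen-5(1H)-one (target numbering) | COc1cccc(C[C@@]2(C)CC[C@]3(C)C(=O)CCC[C@H]3[C@H]2C)c1O[Si](C(C)C)(C(C)C)C(C)C | intermediate
23 | potassium enolate of 22 (C5–OK, C5=C6) | COc1cccc(C[C@@]2(C)CC[C@]3(C)C(O[K])=CCC[C@H]3[C@H]2C)c1O[Si](C(C)C)(C(C)C)C(C)C | intermediate
24 | (1R,2R,4aS,8aS)-1,2,4a-trimethyl-2-(ArCH2)-1,2,3,4,4a,7,8,8a-octahydronaphthalen-5-yl trifluoromethanesulfonate | COc1cccc(C[C@@]2(C)CC[C@]3(C)C(OS(=O)(=O)C(F)(F)F)=CCC[C@H]3[C@H]2C)c1O[Si](C(C)C)(C(C)C)C(C)C | intermediate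
25 | triisopropyl[2-methoxy-6-(DecCH2)phenoxy]silane | COc1cccc(C[C@@]2(C)CC[C@]3(C)C(C)=CCC[C@H]3[C@H]2C)c1O[Si](C(C)C)(C(C)C)C(C)C | intermediate
26 | triisopropyl[2-methoxy-6-(DecCH2)-4-(4,4,5,5-tetramethyl-1,3,2-dioxaborolan-2-yl)phenoxy]silane | COc1cc(B2OC(C)(C)C(C)(C)O2)cc(C[C@@]2(C)CC[C@]3(C)C(C)=CCC[C@H]3[C@H]2C)c1O[Si](C(C)C)(C(C)C)C(C)C | intermediate
27 | 3-methoxy-5-(DecCH2)-4-[(triisopropylsilyl)oxy]phenol | COc1cc(O)cc(C[C@@]2(C)CC[C@]3(C)C(C)=CCC[C@H]3[C@H]2C)c1O[Si](C(C)C)(C(C)C)C(C)C | intermediate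
28 | sodium 4-[(E)-{2-hydroxy-4-methoxy-6-(DecCH2)-5-[(triisopropylsilyl)oxy]phenyl}diazenyl]benzenesulfonate | COc1cc(O)c(/N=N/c2ccc(cc2)S(=O)(=O)[O-])c(C[C@@]2(C)CC[C@]3(C)C(C)=CCC[C@H]3[C@H]2C)c1O[Si](C(C)C)(C(C)C)C(C)C.[Na+] | intermediate
29 | 2-amino-5-methoxy-3-(DecCH2)-4-[(triisopropylsilyl)oxy]phenol | COc1cc(O)c(N)c(C[C@@]2(C)CC[C@]3(C)C(C)=CCC[C@H]3[C@H]2C)c1O[Si](C(C)C)(C(C)C)C(C)C | intermediate
30 | 6-diazo-3-methoxy-5-(DecCH2)-4-[(triisopropylsilyl)oxy]cyclohexa-2,4-dien-1-one | O=C1C=C(OC)C(O[Si](C(C)C)(C(C)C)C(C)C)=C(C[C@@]2(C)CC[C@]3(C)C(C)=CCC[C@H]3[C@H]2C)C1=[N+]=[N-] | intermediate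
31 | methanol | CO | starting material
32 | {3-methoxy-5-(DecCH2)-4-[(triisopropylsilyl)oxy]cyclopenta-2,4-dien-1-ylidene}methanone (ketene) | O=C=C1C=C(OC)C(O[Si](C(C)C)(C(C)C)C(C)C)=C1C[C@@]1(C)CC[C@]2(C)C(C)=CCC[C@H]2[C@H]1C | intermediate
33 | methyl 3-methoxy-5-(DecCH2)-4-[(triisopropylsilyl)oxy]cyclopenta-2,4-diene-1-carboxylate (C1′ labile, one epimer drawn) | COC(=O)[C@H]1C=C(OC)C(O[Si](C(C)C)(C(C)C)C(C)C)=C1C[C@@]1(C)CC[C@]2(C)C(C)=CCC[C@H]2[C@H]1C | intermediate
34 | methyl 3-methoxy-4-oxo-5-(DecCH2)cyclopent-2-ene-1-carboxylate (C1′ and C5′ epimer mixture, left undefined) | COC(=O)C1C=C(OC)C(=O)C1C[C@@]1(C)CC[C@]2(C)C(C)=CCC[C@H]2[C@H]1C | intermediate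
35 | sodium dienolate of 34 (C4′–ONa, C1′=C2′, C3′=C4′; C5′ undefined) | COC(=O)C1=CC(OC)=C(O[Na])C1C[C@@]1(C)CC[C@]2(C)C(C)=CCC[C@H]2[C@H]1C | intermediate
36 | methyl (1S,5S)-1-hydroxy-3-methoxy-4-oxo-5-(DecCH2)cyclopent-2-ene-1-carboxylate (C5′ epimer of the target) | COC(=O)[C@]1(O)C=C(OC)C(=O)[C@H]1C[C@@]1(C)CC[C@]2(C)C(C)=CCC[C@H]2[C@H]1C | intermediate
37 | dysidenone A, methyl (1S,5R)-1-hydroxy-3-methoxy-4-oxo-5-(DecCH2)cyclopent-2-ene-1-carboxylate | COC(=O)[C@]1(O)C=C(OC)C(=O)[C@@H]1C[C@@]1(C)CC[C@]2(C)C(C)=CCC[C@H]2[C@H]1C | target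

Total step count: 21 steps.
Longest linear sequence: 18 steps (steps 1–5 and 9–21, from 2-methylcyclohex-2-en-1-one); the arene branch (steps 6–8) joins at step 9.

Steps most likely to fail

1. Step 19 (key step). After loss of nitrogen the carbene may insert into the O–H bond of methanol faster than the ring carbon shifts, or the cyclopentadiene may scramble by 1,5-hydrogen shifts before it is desilylated. Fallback: a benzilic acid-type ring contraction that needs no diazo compound and puts the C1′ hydroxyl in directly. It sets out from aminophenol 29. Removal of the silyl group with Bu4NF and oxidation in aqueous acid (FeCl3, dilute HCl, THF; the quinone imine hydrolyses) should give 2-hydroxy-5-methoxy-3-(DecCH2)-1,4-benzoquinone F1. Aqueous KOH in dioxane under argon should then contract the ring through the ortho-quinone tautomer (hydroxide adds to one carbonyl and the neighbouring ring carbon shifts; either mode gives the same skeleton) to 1-hydroxy-3-methoxy-4-oxo-5-(DecCH2)cyclopent-2-ene-1-carboxylic acid F2. Esterification of F2 with Me3SiCHN2 in MeOH/toluene, separation of the C1′ epimers and equilibration of C5′ with DBU return to the route at 37.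

2. Step 17. The diazonium ion may attack Ar-C4 (between OH and OMe) instead of Ar-C6, or be consumed by electron transfer from the electron-rich phenoxide. Fallback: place nitrogen by conjugate addition to a quinone, where the methoxy group fixes the regiochemistry. It sets out from phenol 27. Bu4NF and then Ag2O should give 2-methoxy-6-(DecCH2)-1,4-benzoquinone F3. NaN3 in AcOH/THF should add at Ar-C6 (β to the Ar-C2 carbonyl, the one not deactivated as a vinylogous ester), and the azidohydroquinone loses N2 to give 2-amino-5-methoxy-3-(DecCH2)-1,4-benzoquinone F4. Na2S2O4 reduces F4 to 2-amino-5-methoxy-3-(DecCH2)benzene-1,4-diol F5. TIPSCl/imidazole silylates both hydroxyls to the bis(triisopropylsilyl) ether F6, and K2CO3 in MeOH removes only the unhindered Ar-C5 silyl group, which returns to the route at 29.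

3. Step 1. The alkenyl Grignard reagent may add with low enantioselectivity because a ligand-free copper pathway or direct addition competes with the chiral catalyst. Fallback: resolution in place of asymmetric catalysis. The same three-component coupling of 1, 2 and 3 with CuBr·SMe2 and no chiral ligand gives racemic trans-2-methyl-2-(prop-2-en-1-yl)-3-(prop-1-en-2-yl)cyclohexan-1-one F7. Ketalisation with the bis(trimethylsilyl) ether of (R,R)-hydrobenzoin and TMSOTf gives two diastereomeric ketals; the (2R,3R,6S,7S)-2,3-diphenyl ketal F8 is separated by chromatography or crystallisation, and mild acid hydrolysis returns to the route at 5.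

Further compounds
F1 | step 19 | 2-hydroxy-5-methoxy-3-(DecCH2)cyclohexa-2,5-diene-1,4-dione | COC1=CC(=O)C(O)=C(C[C@@]2(C)CC[C@]3(C)C(C)=CCC[C@H]3[C@H]2C)C1=O
F2 | step 19 | 1-hydroxy-3-methoxy-4-oxo-5-(DecCH2)cyclopent-2-ene-1-carboxylic acid (C1′ and C5′ undefined) | OC(=O)C1(O)C=C(OC)C(=O)C1C[C@@]1(C)CC[C@]2(C)C(C)=CCC[C@H]2[C@H]1C
F3 | step 17 | 2-methoxy-6-(DecCH2)cyclohexa-2,5-diene-1,4-dione | COC1=CC(=O)C=C(C[C@@]2(C)CC[C@]3(C)C(C)=CCC[C@H]3[C@H]2C)C1=O
F4 | step 17 | 2-amino-5-methoxy-3-(DecCH2)cyclohexa-2,5-diene-1,4-dione | COC1=CC(=O)C(N)=C(C[C@@]2(C)CC[C@]3(C)C(C)=CCC[C@H]3[C@H]2C)C1=O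
F5 | step 17 | 2-amino-5-methoxy-3-(DecCH2)benzene-1,4-diol | COc1cc(O)c(N)c(C[C@@]2(C)CC[C@]3(C)C(C)=CCC[C@H]3[C@H]2C)c1O
F6 | step 17 | 4-methoxy-2-(DecCH2)-3,6-bis[(triisopropylsilyl)oxy]aniline | COc1cc(O[Si](C(C)C)(C(C)C)C(C)C)c(N)c(C[C@@]2(C)CC[C@]3(C)C(C)=CCC[C@H]3[C@H]2C)c1O[Si](C(C)C)(C(C)C)C(C)C
F7 | step 1 | racemic (2S*,3S*)-2-methyl-2-(prop-2-en-1-yl)-3-(prop-1-en-2-yl)cyclohexan-1-one (one enantiomer drawn) | C=CC[C@]1(C)C(=O)CCC[C@H]1C(C)=C
F8 | step 1 | (2R,3R,6S,7S)-6-methyl-2,3-diphenyl-6-(prop-2-en-1-yl)-7-(prop-1-en-2-yl)-1,4-dioxaspiro[4.5]decane | C=CC[C@]1(C)C2(O[C@H](c3ccccc3)[C@@H](c3ccccc3)O2)CCC[C@H]1C(C)=C
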